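The runs come from a simulation with constants of no real substance; noise was put on by code.

**Reading time.** At the reading, 15 h after mixing, the share asked for is a ratio of two accumulated products. As the steps are written, both paths are first order in free catalyst and in partner, so these cancel from the ratio of rates and leave one dimensionless number, the selectivity factor s, the ratio of the two paths' rates at equal substrate. Replacing the curve by its mean gives share = s·m/(1+s·m), where m is the mean c(left-handed substrate)/c(right-handed substrate), roughly one minus the left-handed product over one minus the right-handed product, as fractions of both substrates charged.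

in all of them: free catalyst 85 µM; added ligand 0.28 mM
- eta: left-handed substrate 0.067 M; right-handed substrate 0.067 M; partner 0.22 M; temperature 10 °C; run made earlier
- beta: left-handed substrate 0.15 M; right-handed substrate 0.15 M; partner 0.22 M; temperature 32 °C; run made earlier
- oak: left-handed substrate 0.10 M; right-handed substrate 0.10 M; partner 0.220 M; temperature 40 °C; time 15 h
- cedar: left-handed substrate 0.10 M; right-handed substrate 0.10 M; partner 0.220 M; temperature 20 °C; time 15 h
- alder: left-handed substrate 0.10 M; right-handed substrate 0.10 M; partner 0.220 M; temperature 0 °C; time 15 h

- eta (time / h: left-handed product / %, right-handed product / %): 8.00: 2.9, 0.7; 20.0: 5.2, 0; 40.0: 9.5, 4.1; 72.0: 14.4, 4.2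
- beta (time / h: left-handed product / %, right-handed product / %): 1.33: 1.7, 0; 3.00: 3.4, 1.6; 6.00: 4.2, 2.1; 15.0: 6.6, 4.8

(readings scatter by 1 percentage point)

- the best flask by share of left-handed product in all that became left-handed product or right-handed product; "all alike" if 1.5 percentage points covers them all (oak / cedar / alder / all alike)
- share of left-handed product in all that became left-handed product or right-handed product, oak
- share of left-handed product in all that became left-handed product or right-handed product, cedar
- share of left-handed product in all that became left-handed product or right-handed product, alder

- free catalyst is single-handed; left-handed substrate and right-handed substrate are mirror images of each other, charged as a racemate, each of them at the stated concentration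
- the earlier runs were read with a standard deviation of 1 percentage point
- steps thought possible: partner + free catalyst + left-handed substrate -> free catalyst + left-handed product; partner + free catalyst + right-handed substrate -> free catalyst + right-handed product; left-handed substrate <-> right-handed substrate; free catalyst + added ligand <-> idle complex; partner -> decomposed reagent; free catalyst -> spent catalyst

**Reading s.** Summing each run's four readings tames the scatter. The summed products stand at 3.56 to one in eta and 1.87 to one in beta, though beta's right-handed sum is 8.50 % with 1 percentage point of scatter per reading. Taken as s, these two read ratios set a straight line of ln s against reciprocal temperature with slope 2520 K. It gives s = 4.93 for alder, 2.62 for cedar and 1.51 for oak, the selectivity factor reckoned for oak. The shares are then 83.1 %, 72.4 % and 60.2 %, and alder leads.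

**One number enough?** Beta's last reading gives m = 0.981, which, borrowed for oak, lowers the share reckoned there by 0.46 points. The reckoning therefore keeps s/(1+s) for its shares.

**The forecast** names alder, with 60 %, 72 % and 83 % for oak, cedar and alder, and calls its slope “steep and uncertain”.

**The flasks** give 65.2 %, 71.4 % and 78.1 % for oak, cedar and alder, so alder is best.

    partner + free catalyst + left-handed substrate → free catalyst + left-handed product (k = 1500 M⁻² h⁻¹, Ea = 39.0 kJ mol⁻¹)
    partner + free catalyst + right-handed substrate → free catalyst + right-handed product (k = 770 M⁻² h⁻¹, Ea = 50.0 kJ mol⁻¹)
    left-handed substrate ⇌ right-handed substrate (k = 0.0140 h⁻¹, Ea = 102 kJ mol⁻¹)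
    free catalyst + added ligand ⇌ idle complex (K = 69000 M⁻¹, k = 130 M⁻¹ h⁻¹, Ea = 49.0 kJ mol⁻¹, ΔH = −11.0 kJ mol⁻¹)
    partner → decomposed reagent (k = 0.00350 h⁻¹, Ea = 115 kJ mol⁻¹)
    free catalyst → spent catalyst (k = 0.0750 h⁻¹, Ea = 107 kJ mol⁻¹)
    (constants at 40 °C)

**What ran.** In oak both paths ran while free catalyst fell to 19.6 % by 15.0 h, with 55.2 % spent and 25.3 % idle, and left-handed substrate kept 84 % of its charge; m = 0.958 turns the share into s = 1.95, above the 1.51 reckoned and beside the ratio of the two constants at 40 °C, 1.95. In a repeat of alder at −25 °C, the constants give s = 5.89, and the flask reached a share of 85.4 % with left-handed product at 0.412 %.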